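**Retrosynthetic overview**

1. The target is guibourtinidol-(4α→8)-fisetinidol. Rings D, E and F (lower unit) are bought intact as (−)-fisetinidol; only ring C of the upper unit has to be built, with C2, C3 and C4 all-trans.
2. Last disconnections: hydrogenolysis of all O-protecting groups; before that, the 3-OH of ring C and the 7-OH of ring D are unmasked together from one silicon atom that bridges C3 and O7 of ring D (Tamao–Fleming oxidation).
3. Key disconnection: ring C is opened at O1–C2 and C3–C4 to an o-quinone methide of ring A (O1=C8a–C4a=C4, with C4 carrying C8 of ring D) and an (E)-styrylsilane of ring B tied to O7 of ring D. Forward, one intramolecular hetero-[4+2] closes ring C and a temporary six-membered oxasiline ring.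
4. The o-quinone methide precursor comes from the 8-magnesiated, silicon-tethered fisetinidol derivative and 4-(benzyloxy)-2-hydroxybenzaldehyde (interflavan C4–C8 bond). The tether comes from alkyne hydrosilylation, and C8 of ring D is reached by ortho-metalation between O7 and O1.
5. Enabling feature: O1 of ring A is ortho to C4 (o-quinone methide), ring B has a para oxygen (cation at C2), and the 7-OH of ring D is ortho to C8, so O7 of ring D and the oxygen on C3 are 1,5-related across the interflavan bond. One silicon can therefore stand in for the C3 oxygen in a ring O7–C7–C8–C4–C3–Si, and the ortho oxygen that shields C4 from external partners becomes the delivery arm.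

Key step: step 8

Assumption: (−)-fisetinidol is taken as the purchasable enantiopure natural product with the (2R,3S) configuration, so rings D, E and F and their two stereocentres come from the chiral pool and are not touched.

**Route**

Step 1
Reactants: 1 (−)-fisetinidol
Product: 2 (2R,3S)-2-(2,2-diphenyl-1,3-benzodioxol-5-yl)chroman-3,7-diol
Conditions: Ph2CCl2 (1.3 equiv), K2CO3, MeCN, 50 °C
Reagents that add atoms: dichlorodiphenylmethane, ClC(Cl)(c1ccccc1)c1ccccc1
Why: Catechol ketalisation: only the ortho-dihydroxy pair of ring E can form a stable five-membered diaryl ketal, whereas a monoalkylated 7-OH or 3-OH would be an α-chloro ether that hydrolyses back on work-up.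

Step 2
Reactants: 2 (2R,3S)-2-(2,2-diphenyl-1,3-benzodioxol-5-yl)chroman-3,7-diol
Product: 3 (2R,3S)-2-(2,2-diphenyl-1,3-benzodioxol-5-yl)-7-(methoxymethoxy)chroman-3-ol
Conditions: MOMCl, K2CO3, acetone, 0 °C → rt
Reagents that add atoms: chloromethyl methyl ether, COCCl
Why: Williamson etherification: carbonate deprotonates only the remaining phenol (7-OH of ring D), not the secondary 3-OH, and installs the acetal that later directs metalation.

Step 3
Reactants: 3 (2R,3S)-2-(2,2-diphenyl-1,3-benzodioxol-5-yl)-7-(methoxymethoxy)chroman-3-ol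
Product: 4 (2R,3S)-3-(benzyloxy)-2-(2,2-diphenyl-1,3-benzodioxol-5-yl)-7-(methoxymethoxy)chroman
Conditions: NaH, BnBr, Bu4NI (cat.), DMF, 0 °C → rt
Reagents that add atoms: benzyl bromide, BrCc1ccccc1
Why: Williamson benzylation of the secondary alkoxide, as is routine for flavan-3-ols; C2 and C3 should not epimerise under these conditions.

Step 4
Reactants: 4 (2R,3S)-3-(benzyloxy)-2-(2,2-diphenyl-1,3-benzodioxol-5-yl)-7-(methoxymethoxy)chroman
Product: 6 (2R,3S)-3-(benzyloxy)-2-(2,2-diphenyl-1,3-benzodioxol-5-yl)-8-iodo-7-(methoxymethoxy)chroman, via 8-lithio species 5 (not isolated)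
Conditions: n-BuLi, TMEDA, THF, −78 → −20 °C; then I2, THF, −78 °C
Reagents that add atoms: iodine, II
Why: Directed ortho-metalation: C8 is the only position flanked by two oxygen directors (the MOM ether on O7 and the ring oxygen O1 of ring F), so lithium should go there rather than to C6, and iodine then traps the aryllithium.

Step 5
Reactants: 6 (2R,3S)-3-(benzyloxy)-2-(2,2-diphenyl-1,3-benzodioxol-5-yl)-8-iodo-7-(methoxymethoxy)chroman
Product: 7 (2R,3S)-3-(benzyloxy)-2-(2,2-diphenyl-1,3-benzodioxol-5-yl)-8-iodochroman-7-ol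
Conditions: HCl (cat.), MeOH/THF 1:1, 40 °C
Reagents that add atoms: none
Why: Acid-catalysed acetal exchange removes the phenolic MOM ether under conditions that the hindered diaryl ketal (which needs hot aqueous acid), the benzyl ether and the aryl iodide should survive.

Step 6
Reactants: 7 (2R,3S)-3-(benzyloxy)-2-(2,2-diphenyl-1,3-benzodioxol-5-yl)-8-iodochroman-7-ol; 8 1-(benzyloxy)-4-ethynylbenzene; 9 chlorodiisopropylsilane
Product: 11 (2R,3S)-3-(benzyloxy)-7-({[(E)-2-(4-benzyloxyphenyl)ethenyl]diisopropylsilyl}oxy)-2-(2,2-diphenyl-1,3-benzodioxol-5-yl)-8-iodochroman, via chlorosilane 10 (not isolated)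
Conditions: 8 + 9, Pt2(dvds)3/P(t-Bu)3 (0.5 mol %, zerovalent platinum), toluene, rt; then 7, imidazole, DMAP (cat.), CH2Cl2, rt
Reagents that add atoms: none
Why: Platinum-catalysed syn, anti-Markovnikov hydrosilylation of the terminal alkyne should give the (E)-β-silylstyrene, whose Si–Cl bond then silylates the phenol as in a TIPS-type protection; the two isopropyl groups make the aryl silyl ether robust.

Step 7
Reactants: 11 (2R,3S)-3-(benzyloxy)-7-({[(E)-2-(4-benzyloxyphenyl)ethenyl]diisopropylsilyl}oxy)-2-(2,2-diphenyl-1,3-benzodioxol-5-yl)-8-iodochroman; 12 4-(benzyloxy)-2-hydroxybenzaldehyde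
Product: 15 [4-(benzyloxy)-2-hydroxyphenyl][(2R,3S)-3-(benzyloxy)-7-({[(E)-2-(4-benzyloxyphenyl)ethenyl]diisopropylsilyl}oxy)-2-(2,2-diphenyl-1,3-benzodioxol-5-yl)chroman-8-yl]methanol (both carbinol epimers), via arylmagnesium chloride 13 (not isolated), via sodium phenolate 14 (not isolated)
Conditions: 11, iPrMgCl·LiCl, THF, −15 → 0 °C; 12, NaH, THF, 0 °C; combine at −40 → 0 °C; pH 7 buffer
Reagents that add atoms: none
Why: Iodine–magnesium exchange gives an aryl–magnesium that, unlike an aryllithium, should not suffer O→C silyl migration at low temperature, and its 1,2-addition to the chelated phenolate-aldehyde forms the interflavan C4–C8 bond; the carbinol configuration is irrelevant because it is erased in step 8.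

Step 8
Reactants: 15 [4-(benzyloxy)-2-hydroxyphenyl][(2R,3S)-3-(benzyloxy)-7-({[(E)-2-(4-benzyloxyphenyl)ethenyl]diisopropylsilyl}oxy)-2-(2,2-diphenyl-1,3-benzodioxol-5-yl)chroman-8-yl]methanol
Product: 17 silicon-bridged cycloadduct with ring C closed, (2R,3S,4S) in ring C, C3 bonded to Si(iPr)2 which is bonded to O7 of ring D (oxasiline trans-fused to ring C), via o-quinone methide 16 (not isolated)
Conditions: TRIP [3,3'-bis(2,4,6-triisopropylphenyl)-1,1'-binaphthyl-2,2'-diyl hydrogen phosphate] (10 mol %, whichever enantiomer gives 4S in ring C), 5 Å molecular sieves, toluene, −20 → 0 °C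
Reagents that add atoms: none
Why: Proposed new method: the chiral phosphoric acid should ionise the doubly activated benzhydrol to the hydrogen-bonded (E)-o-quinone methide 16 (O1=C8a–C4a=C4 of ring A), in which ring D stands perpendicular and holds O7 with its silicon-bound alkene directly under C4, so that the silicon-bearing carbon C3 attacks C4 and the C2 cation thus formed, stabilised by the β-silicon and by the para-benzyloxyphenyl ring B, is captured by O1, which amounts to an asynchronous intramolecular hetero-Diels–Alder reaction with inverse electron demand. The closest known reaction types are the chiral Brønsted acid-catalysed [4+2] cycloaddition of o-quinone methides from o-hydroxybenzhydrols with styrenes, the intramolecular o-quinone methide hetero-Diels–Alder reaction and the silicon-tethered Diels–Alder reaction of vinylsilanes; what is new is a vinylsilane that keeps its silicon as the 2π partner of an o-quinone methide. Ring C closes by the O1–C2 bond in a 6-exo-trig attack of O1 on the quinoid bond between C2 and C1 of ring B, and the temporary oxasiline ring (C4–C8–C7–O7–Si–C3) closes by the C3–C4 bond, again 6-exo-trig. C2 and C3 come out trans because the (E)-alkene adds suprafacially, C3 and C4 come out trans because the short O7–Si link can reach C3 only from the exo side of the (E)-methide (trans-fused oxasiline, ring B endo, all three substituents of ring C equatorial), and the absolute sense (4S) is left to the phosphate bound at O1 because the lower-unit stereocentres sit far above the opposite face; the hand of the acid has to be confirmed in the first run, the other facial isomer being a separable diastereomer. The step needs closure at C2 to outrun loss of silicon from the β-silyl cation, which the two isopropyl groups on silicon, the weakly nucleophilic phosphate and the antiperiplanar alignment of C3–Si with the forming O1–C2 bond are there to secure, while regiochemistry is fixed twice, by the tether and by the cation-stabilising groups on C2.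

Step 9
Reactants: 17 silicon-bridged cycloadduct
Product: 18 7,4'-di-O-benzyl-guibourtinidol-(4α→8)-[3-O-benzyl-3',4'-O-diphenylmethylene-fisetinidol], with free 3-OH on ring C and free 7-OH on ring D
Conditions: KF, KHCO3, 30% aq. H2O2, THF/MeOH 1:1, 45 °C
Reagents that add atoms: hydrogen peroxide, OO
Why: Tamao–Fleming oxidation: the silicon already has an oxygen ligand, so fluoride and peroxide should form the hypervalent silicate in which C3 migrates from silicon to oxygen with retention, giving the (3S)-alcohol trans to both aryl groups while the Si–O7 bond is cleaved to free the ring-D phenol.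

Step 10
Reactants: 18 protected dimer
Product: 19 guibourtinidol-(4α→8)-fisetinidol, (2R,3S,4S)-2-(4-hydroxyphenyl)-4-[(2R,3S)-2-(3,4-dihydroxyphenyl)-3,7-dihydroxychroman-8-yl]chroman-3,7-diol
Conditions: H2 (1 atm), Pd(OH)2/C, THF/MeOH 1:1, rt
Reagents that add atoms: none
Why: Catalytic hydrogenolysis should cleave the three benzyl ethers and the diphenylmethylene ketal in one operation, as in the usual deprotection of benzylated oligoflavanoids, without touching the ring C–O bonds or any stereocentre.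

**Compound list**

1 | (−)-fisetinidol, (2R,3S)-2-(3,4-dihydroxyphenyl)chroman-3,7-diol | Oc1ccc2c(c1)O[C@H](c1ccc(O)c(O)c1)[C@@H](O)C2 | starting material
2 | (2R,3S)-2-(2,2-diphenyl-1,3-benzodioxol-5-yl)chroman-3,7-diol | Oc1ccc2c(c1)O[C@H](c1ccc3OC(c4ccccc4)(c4ccccc4)Oc3c1)[C@@H](O)C2 | intermediate
3 | (2R,3S)-2-(2,2-diphenyl-1,3-benzodioxol-5-yl)-7-(methoxymethoxy)chroman-3-ol | COCOc1ccc2c(c1)O[C@H](c1ccc3OC(c4ccccc4)(c4ccccc4)Oc3c1)[C@@H](O)C2 | intermediate
4 | (2R,3S)-3-(benzyloxy)-2-(2,2-diphenyl-1,3-benzodioxol-5-yl)-7-(methoxymethoxy)chroman | COCOc1ccc2c(c1)O[C@H](c1ccc3OC(c4ccccc4)(c4ccccc4)Oc3c1)[C@@H](OCc1ccccc1)C2 | intermediate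
5 | 8-lithio derivative of 4 | COCOc1ccc2c(c1[Li])O[C@H](c1ccc3OC(c4ccccc4)(c4ccccc4)Oc3c1)[C@@H](OCc1ccccc1)C2 | intermediate (not isolated)
6 | (2R,3S)-3-(benzyloxy)-2-(2,2-diphenyl-1,3-benzodioxol-5-yl)-8-iodo-7-(methoxymethoxy)chroman | COCOc1ccc2c(c1I)O[C@H](c1ccc3OC(c4ccccc4)(c4ccccc4)Oc3c1)[C@@H](OCc1ccccc1)C2 | intermediate
7 | (2R,3S)-3-(benzyloxy)-2-(2,2-diphenyl-1,3-benzodioxol-5-yl)-8-iodochroman-7-ol | Oc1ccc2c(c1I)O[C@H](c1ccc3OC(c4ccccc4)(c4ccccc4)Oc3c1)[C@@H](OCc1ccccc1)C2 | intermediate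
8 | 1-(benzyloxy)-4-ethynylbenzene | C#Cc1ccc(OCc2ccccc2)cc1 | starting material
9 | chlorodiisopropylsilane | CC(C)[SiH](Cl)C(C)C | starting material
10 | chloro[(E)-2-(4-benzyloxyphenyl)ethenyl]diisopropylsilane | CC(C)[Si](Cl)(/C=C/c1ccc(OCc2ccccc2)cc1)C(C)C | intermediate (not isolated)
11 | (2R,3S)-3-(benzyloxy)-7-({[(E)-2-(4-benzyloxyphenyl)ethenyl]diisopropylsilyl}oxy)-2-(2,2-diphenyl-1,3-benzodioxol-5-yl)-8-iodochroman | CC(C)[Si](/C=C/c1ccc(OCc2ccccc2)cc1)(C(C)C)Oc1ccc2c(c1I)O[C@H](c1ccc3OC(c4ccccc4)(c4ccccc4)Oc3c1)[C@@H](OCc1ccccc1)C2 | intermediate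
12 | 4-(benzyloxy)-2-hydroxybenzaldehyde | O=Cc1ccc(OCc2ccccc2)cc1O | starting material
13 | 8-(chloromagnesio) derivative of 11 | CC(C)[Si](/C=C/c1ccc(OCc2ccccc2)cc1)(C(C)C)Oc1ccc2c(c1[Mg]Cl)O[C@H](c1ccc3OC(c4ccccc4)(c4ccccc4)Oc3c1)[C@@H](OCc1ccccc1)C2 | intermediate (not isolated)
14 | sodium 5-(benzyloxy)-2-formylphenolate | [Na+].[O-]c1cc(OCc2ccccc2)ccc1C=O | intermediate (not isolated)
15 | [4-(benzyloxy)-2-hydroxyphenyl][(2R,3S)-3-(benzyloxy)-7-({[(E)-2-(4-benzyloxyphenyl)ethenyl]diisopropylsilyl}oxy)-2-(2,2-diphenyl-1,3-benzodioxol-5-yl)chroman-8-yl]methanol, both carbinol epimers | CC(C)[Si](/C=C/c1ccc(OCc2ccccc2)cc1)(C(C)C)Oc1ccc2c(c1C(O)c1ccc(OCc3ccccc3)cc1O)O[C@H](c1ccc3OC(c4ccccc4)(c4ccccc4)Oc3c1)[C@@H](OCc1ccccc1)C2 | intermediate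
16 | (E)-o-quinone methide of ring A: 3-(benzyloxy)-6-(arylmethylidene)cyclohexa-2,4-dien-1-one, aryl = C8 of the silyl-tethered ring D of 15 | O=C1C=C(OCc2ccccc2)C=C/C1=C\c1c(O[Si](C(C)C)(C(C)C)/C=C/c2ccc(OCc3ccccc3)cc2)ccc2c1O[C@H](c1ccc3OC(c4ccccc4)(c4ccccc4)Oc3c1)[C@@H](OCc1ccccc1)C2 | intermediate (not isolated)
17 | silicon-bridged cycloadduct: (2R,3S,4S)-7-(benzyloxy)-2-(4-benzyloxyphenyl)chroman whose C3 is bonded to Si(iPr)2 and whose C4 is bonded to C8 of the protected fisetinidol unit, the silicon being bonded to O7 of ring D (oxasiline trans-fused to ring C) | C(c1ccccc1)Oc1ccc([C@H]2Oc3cc(OCc4ccccc4)ccc3[C@H]3c4c(O[Si](C(C)C)(C(C)C)[C@H]23)ccc5c4O[C@H](c4ccc6OC(c7ccccc7)(c7ccccc7)Oc6c4)[C@@H](OCc4ccccc4)C5)cc1 | intermediate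
18 | (2R,3S,4S)-7-(benzyloxy)-2-(4-benzyloxyphenyl)-4-[(2R,3S)-3-(benzyloxy)-2-(2,2-diphenyl-1,3-benzodioxol-5-yl)-7-hydroxychroman-8-yl]chroman-3-ol | C(c1ccccc1)Oc1ccc([C@H]2Oc3cc(OCc4ccccc4)ccc3[C@@H](c3c(O)ccc4c3O[C@H](c3ccc5OC(c6ccccc6)(c6ccccc6)Oc5c3)[C@@H](OCc3ccccc3)C4)[C@@H]2O)cc1 | intermediate
19 | guibourtinidol-(4α→8)-fisetinidol, (2R,3S,4S)-2-(4-hydroxyphenyl)-4-[(2R,3S)-2-(3,4-dihydroxyphenyl)-3,7-dihydroxychroman-8-yl]chroman-3,7-diol | Oc1ccc([C@H]2Oc3cc(O)ccc3[C@@H](c3c(O)ccc4c3O[C@H](c3ccc(O)c(O)c3)[C@@H](O)C4)[C@@H]2O)cc1 | target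

**Step count**

Total steps: 10. Longest linear sequence: 10 steps (1 → 19); compounds 8, 9 and 12 are bought and enter directly, so there is no separate branch.

**Steps most likely to fail**

Step 8 (proposed new method). What may go wrong: loss of silicon from the β-silyl cation before O1 closes on C2 (open-chain alkenylation instead of ring closure), or insufficient control of the o-quinone methide face by the chiral acid. The fallback uses known chemistry only; it sets out from 4 and comes back at 18. Aryllithium 5, made as in step 4, is added to sodium phenolate 14 to give the 7-O-MOM o-hydroxybenzhydrol F1. Alkyne 8 is hydroborated with catecholborane to the catechol alkenylboronate F2 and hydrolysed to the (E)-alkenylboronic acid F3. Under chiral 3,3'-dibromo-BINOL catalysis, F3 adds in conjugate fashion to the o-quinone methide F4 released from F1 (alkenyl transfer from boron held at O1, catalyst-controlled at C4) to give the (S)-1,1-diarylallyl phenol F5. Shi epoxidation with the L-sorbose-derived enantiomer of the fructose ketone (KHSO5, pH 10.5) gives the (2S,3S)-epoxide F6. The ring-A phenol opens F6 at the benzylic carbon with inversion (6-endo, trace CSA) to give the 2,3-trans-3,4-trans flavan-3-ol F7, and acidic methanolysis of the MOM ether (HCl, MeOH) gives 18. Ring C is then closed by the same O1–C2 bond, but stepwise, with the two catalyst-controlled events separated.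

Step 9. What may go wrong: Peterson-type β-elimination, because the C3–Si bond is antiperiplanar to the benzylic C2–O1 bond and activation at silicon may reopen ring C faster than C3 migrates to oxygen; or slow oxidation of the hindered diisopropylsilyl group. The fallback sets out from 17, comes back at 18, and turns the elimination into the route. CSA in MeOH/CH2Cl2 opens 17 by anti elimination to the (E)-alkene phenol F8, with C4 untouched and silicon left on O7 of ring D as a methoxydiisopropylsilyl ether that keeps this phenol out of the next step. Shi epoxidation (same ketone as above) gives epoxide F9, and 6-endo opening by the ring-A phenol gives the silyl-protected flavan-3-ol F10. Bu4NF removes the silyl ether to give 18.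

Step 7. What may go wrong: migration of silicon from O7 to C8 in the ortho-metalated aryl silyl ether, or sluggish addition of the doubly ortho-substituted aryl–magnesium to the phenolate-deactivated aldehyde. The fallback sets out from 11 and 12 and comes back at 15. Compound 12 is O-allylated (allyl bromide, K2CO3, acetone) to 2-(allyloxy)-4-(benzyloxy)benzaldehyde F11. Nozaki–Hiyama–Kishi coupling of iodide 11 with F11 (CrCl2, NiCl2 cat., DMF) gives the O-allyl benzhydrol F12 through a weakly basic aryl–chromium species that adds to the now fully electrophilic aldehyde. Pd(PPh3)4 and morpholine remove the allyl group under neutral conditions to give 15.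

Further compounds
F1 | step 8 | [4-(benzyloxy)-2-hydroxyphenyl][(2R,3S)-3-(benzyloxy)-2-(2,2-diphenyl-1,3-benzodioxol-5-yl)-7-(methoxymethoxy)chroman-8-yl]methanol | COCOc1ccc2c(c1C(O)c1ccc(OCc3ccccc3)cc1O)O[C@H](c1ccc3OC(c4ccccc4)(c4ccccc4)Oc3c1)[C@@H](OCc1ccccc1)C2
F2 | step 8 | 2-[(E)-2-(4-benzyloxyphenyl)ethenyl]-1,3,2-benzodioxaborole | c1ccc2OB(/C=C/c3ccc(OCc4ccccc4)cc3)Oc2c1
F3 | step 8 | (E)-[2-(4-benzyloxyphenyl)ethenyl]boronic acid | OB(O)/C=C/c1ccc(OCc2ccccc2)cc1
F4 | step 8 | (E)-o-quinone methide of ring A with 7-O-MOM ring D | O=C1C=C(OCc2ccccc2)C=C/C1=C\c1c(OCOC)ccc2c1O[C@H](c1ccc3OC(c4ccccc4)(c4ccccc4)Oc3c1)[C@@H](OCc1ccccc1)C2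
F5 | step 8 | 5-(benzyloxy)-2-[(1S,2E)-3-(4-benzyloxyphenyl)-1-(7-O-MOM ring-D aryl)prop-2-enyl]phenol | Oc1cc(OCc2ccccc2)ccc1[C@@H](c1c(OCOC)ccc2c1O[C@H](c1ccc3OC(c4ccccc4)(c4ccccc4)Oc3c1)[C@@H](OCc1ccccc1)C2)/C=C/c1ccc(OCc2ccccc2)cc1
F6 | step 8 | (2S,3S)-epoxide of F5 | Oc1cc(OCc2ccccc2)ccc1[C@@H](c1c(OCOC)ccc2c1O[C@H](c1ccc3OC(c4ccccc4)(c4ccccc4)Oc3c1)[C@@H](OCc1ccccc1)C2)[C@@H]1O[C@H]1c1ccc(OCc2ccccc2)cc1
F7 | step 8 | 7-O-MOM (ring D) ether of 18 | C(c1ccccc1)Oc1ccc([C@H]2Oc3cc(OCc4ccccc4)ccc3[C@@H](c3c(OCOC)ccc4c3O[C@H](c3ccc5OC(c6ccccc6)(c6ccccc6)Oc5c3)[C@@H](OCc3ccccc3)C4)[C@@H]2O)cc1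
F8 | step 9 | 5-(benzyloxy)-2-[(1S,2E)-3-(4-benzyloxyphenyl)-1-(7-O-methoxydiisopropylsilyl ring-D aryl)prop-2-enyl]phenol | Oc1cc(OCc2ccccc2)ccc1[C@@H](c1c(O[Si](OC)(C(C)C)C(C)C)ccc2c1O[C@H](c1ccc3OC(c4ccccc4)(c4ccccc4)Oc3c1)[C@@H](OCc1ccccc1)C2)/C=C/c1ccc(OCc2ccccc2)cc1
F9 | step 9 | (2S,3S)-epoxide of F8 | Oc1cc(OCc2ccccc2)ccc1[C@@H](c1c(O[Si](OC)(C(C)C)C(C)C)ccc2c1O[C@H](c1ccc3OC(c4ccccc4)(c4ccccc4)Oc3c1)[C@@H](OCc1ccccc1)C2)[C@@H]1O[C@H]1c1ccc(OCc2ccccc2)cc1
F10 | step 9 | 7-O-methoxydiisopropylsilyl (ring D) ether of 18 | C(c1ccccc1)Oc1ccc([C@H]2Oc3cc(OCc4ccccc4)ccc3[C@@H](c3c(O[Si](OC)(C(C)C)C(C)C)ccc4c3O[C@H](c3ccc5OC(c6ccccc6)(c6ccccc6)Oc5c3)[C@@H](OCc3ccccc3)C4)[C@@H]2O)cc1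
F11 | step 7 | 2-(allyloxy)-4-(benzyloxy)benzaldehyde | C=CCOc1cc(OCc2ccccc2)ccc1C=O
F12 | step 7 | O-allyl ether (ring-A phenol) of 15 | CC(C)[Si](/C=C/c1ccc(OCc2ccccc2)cc1)(C(C)C)Oc1ccc2c(c1C(O)c1ccc(OCc3ccccc3)cc1OCC=C)O[C@H](c1ccc3OC(c4ccccc4)(c4ccccc4)Oc3c1)[C@@H](OCc1ccccc1)C2
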